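Time is what I count here: how many half-lives of the left-handed substrate fit into the run of 50 h.

left-handed substrate 0.16 M; gas 7.5 mM (held); right-handed substrate 0.16 M; time 50 h

- the left-handed product standing at 50 h, as a percentage of the left-handed substrate and right-handed substrate together charged
- the change that raises the amount of left-handed product at 50 h, in percent of the left-handed substrate and right-handed substrate together charged most ("none" if none brings more than 2 percentage points) (south-east / west / none)
- amount of left-handed product at 50 h, in percent of the left-handed substrate and right-handed substrate together charged, after west

- south-east: doubling the saturation concentration of gas, all else as stated
- west: doubling the transfer coefficient of step 3, all else as stated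

- reagent is single-handed; left-handed substrate and right-handed substrate are mirror images of each other, charged as a racemate, each of them at the stated concentration
- two of one species on the left: rate k times its square, two consumed each time
- at the start none of reagent is dissolved
- run time (flask): 50 h
- the handed part of reagent does not stay in what it makes, so the products of the two hands are mirror images too

    reagent + left-handed substrate → left-handed product (k1 = 6.3 × 10⁻⁴ /M/s)
    left-handed substrate ⇌ right-handed substrate (k2 = 7.8 × 10⁻⁶ /s)
    gas ⇌ reagent, rate k3*(csat - [reagent]) (k3 = 2.1 × 10⁻⁴ /s, csat = 7.5 mM)
    2 reagent → self-condensation product (k4 = 5.5 × 10⁻⁴ /M/s)
    reagent + right-handed substrate → right-handed product (k5 = 7.3 × 10⁻⁵ /M/s)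

First I ask which given numbers must be known well. Dissolved reagent relaxes towards a standing level, losing itself to the two substrates at 1.12 × 10⁻⁴ /s and through transfer at 2.1 × 10⁻⁴ /s, a time constant of 0.861 h, far shorter than the run. Self-condensation, taken even at saturation, removes reagent at 8.25 × 10⁻⁶ /s, far less than those two together, so its constant can be rough. The right-handed substrate reacts at 11.6% of the left-handed rate, so its constant can be rough too. The forward half-life of interconversion, 25 h, is shorter than the run, so it matters; I leave that feed out, which puts my figure low. An error in the transfer coefficient reaches the level at 34.8% of its size, one in the saturation concentration at full size, and one in the first rate constant reaches the result at 68.7%.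

Now the numbers. The standing level, supply over total loss, is 4.88 mM. At that level the left-handed substrate falls in a pseudo-first-order way, with 62.6 h as the capture half-life. The run holds 0.799 of them, and the left-handed substrate is half of the charge, so I reckon 21.3%. West raises the level to 5.92 mM, shortens the half-life to 51.7 h and gives 24.4%. South-east halves the half-life, so my choice is south-east.

The forecast gives 23.1% (22% to 24.2%), 26.7% after west (25.5% to 28%) and south-east, with a reagent level “set by supply against capture”. Its first figure stands higher than mine.

The simulation gives 23.1%, then 26.7% after west, and south-east as the best change, which gains 16 percentage points against 3.6 points for west.

In this flask the half-life of the left-handed substrate by capture reads 60 h at 22.7 h, near the capture half-life of 62.6 h and longer than the run, and 68% of the charged left-handed substrate stands at 50.0 h. The neighbour flask read at 20 h has 0.319 capture half-lives behind it, which reckons to 9.93% left-handed product, and that flask holds 9.77%.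

All constants were drawn at random within sensible limits; the flask was simulated.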